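Ring A is disconnected at C4a–C5 and C5–C6, C5 with its hydroxyl being carbon monoxide, and the C7–O ester bond is traced back to a gallate on C8. The key step exploits that ring A is a resorcinol monoester (free OH at C5, gallate at C7, C6–H between them) fused to ring C through C4a and C8a. One rhodium-catalysed carbonylative benzannulation shifts the gallate from C8 to C7, inserts CO and aromatises, so the phenol/ester pattern arises without phenol differentiation. The precursor is an enantiopure dihydropyran (ring C carrying ring B, with C2 and C3 set by a glycolate aldol) bearing a 1-galloyloxyprop-2-ynyl group on C8a.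

Key step: step 11

Remarks on the chemistry:
- Flavan numbering (O1, C2, C3, C4, C4a, C5 to C8, C8a) is used for the atoms that end up in rings A and C, also in open-chain and monocyclic intermediates.
- C8 in 19 and 21 is carried as a mixture of epimers, because it becomes an aromatic carbon in step 11.
- C8a is functionalised through a vinylstannane and tin–lithium exchange, not by C–H lithiation, because alkyllithium bases would attack the aryl benzyl ethers.

Step 1
Reactants: 1 (S)-4-benzyloxazolidin-2-one; 2 benzyloxyacetyl chloride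
Product: 4 (S)-4-benzyl-3-[2-(benzyloxy)acetyl]oxazolidin-2-one, via N-lithio oxazolidinone 3 (not isolated)
Conditions: n-BuLi, THF, −78 °C; then 2, −78 → 0 °C
Reagents that add atoms: none
Why: N-acylation of the lithiated oxazolidinone by an acid chloride at low temperature is the standard entry to glycolate imides and avoids ketene formation from the alkoxyacetyl chloride.

Step 2
Reactants: 4 (S)-4-benzyl-3-[2-(benzyloxy)acetyl]oxazolidin-2-one; 5 3,4,5-tris(benzyloxy)benzaldehyde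
Product: 7 (S)-4-benzyl-3-[(2S,3R)-2-(benzyloxy)-3-hydroxy-3-[3,4,5-tris(benzyloxy)phenyl]propanoyl]oxazolidin-2-one, via (Z)-dibutylboron enolate 6 (not isolated)
Conditions: Bu2BOTf, Et3N, CH2Cl2, −78 → 0 °C; then 5, −78 → 0 °C; H2O2, pH 7 buffer, MeOH, 0 °C
Reagents that add atoms: none
Why: Evans syn glycolate aldol: the (Z)-boron enolate reacts through a closed Zimmerman–Traxler chair in which the benzyl group of the auxiliary shields one enolate face, so the 2,3-syn adduct should form with the configuration that becomes C2 (R) and C3 (R) of the flavan; the benzyloxy carbon is S here only because the acyl carbon outranks the carbinol carbon.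

Step 3
Reactants: 7 aldol adduct
Product: 8 (S)-4-benzyl-3-[(2S,3R)-2-(benzyloxy)-3-[(tert-butyldimethylsilyl)oxy]-3-[3,4,5-tris(benzyloxy)phenyl]propanoyl]oxazolidin-2-one
Conditions: TBSOTf, 2,6-lutidine, CH2Cl2, −78 → 0 °C
Reagents that add atoms: tert-butyldimethylsilyl trifluoromethanesulfonate, CC(C)(C)[Si](C)(C)OS(=O)(=O)C(F)(F)F
Why: Silylation of the secondary aldol hydroxyl with a silyl triflate and a hindered pyridine base; it masks the benzylic oxygen so that it cannot close an oxetane onto C4 in step 5.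

Step 4
Reactants: 8 silylated aldol adduct
Product: 9 (2R,3R)-2-(benzyloxy)-3-[(tert-butyldimethylsilyl)oxy]-3-[3,4,5-tris(benzyloxy)phenyl]propan-1-ol
Conditions: LiBH4, H2O (1 equiv), Et2O, 0 °C
Reagents that add atoms: none
Why: Reductive cleavage of the N-acyloxazolidinone by borohydride at the exocyclic carbonyl gives the primary alcohol (future C4) and returns the auxiliary; silyl and benzyl ethers are inert.

Step 5
Reactants: 9 primary alcohol; 10 (trimethylsilyl)acetylene
Product: 13 tert-butyl{[(1R,2R)-2-(benzyloxy)-1-[3,4,5-tris(benzyloxy)phenyl]-5-(trimethylsilyl)pent-4-yn-1-yl]oxy}dimethylsilane, via primary triflate 11 (not isolated), via lithium (trimethylsilyl)acetylide 12 (not isolated)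
Conditions: Tf2O, 2,6-lutidine, CH2Cl2, −78 °C; then LiC≡CSiMe3 (from 10, n-BuLi), THF/DMPU, −78 → −20 °C
Reagents that add atoms: none
Why: SN2 alkynylation of a primary alkyl triflate by a lithium silylacetylide in a dipolar cosolvent; substitution takes place at the CH2 carbon (C4), so neither stereocentre is touched.

Step 6
Reactants: 13 bis-silylated alkyne
Product: 14 (1R,2R)-2-(benzyloxy)-1-[3,4,5-tris(benzyloxy)phenyl]pent-4-yn-1-ol
Conditions: Bu4NF, THF, 0 °C → rt
Reagents that add atoms: none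
Why: Fluoride-mediated desilylation removes the C-silyl and the O-silyl group in one operation and gives the terminal 4-alkyn-1-ol needed for vinylidene formation.

Step 7
Reactants: 14 alkynol
Product: 15 tributyl{(2R,3R)-3-(benzyloxy)-2-[3,4,5-tris(benzyloxy)phenyl]-3,4-dihydro-2H-pyran-6-yl}stannane
Conditions: W(CO)6 (1.2 equiv), THF, hν (350 nm), rt; then 14, Bu3SnOTf, Et3N, rt
Reagents that add atoms: tributyltin trifluoromethanesulfonate, CCCC[Sn](CCCC)(CCCC)OS(=O)(=O)C(F)(F)F
Why: Tungsten-vinylidene alkynol cycloisomerisation: W(CO)5(THF) (zerovalent tungsten) turns the terminal alkyne into a vinylidene, the C2 hydroxyl adds to its α-carbon in the 6-endo sense (O1–C8a bond), and the alkenyl tungstate is intercepted by the tin triflate instead of a proton, the stannyl-trapping variant of this cyclisation; no stereocentre is formed or disturbed.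

Step 8
Reactants: 15 vinylstannane
Product: 17 (2R,3R)-3-(benzyloxy)-2-[3,4,5-tris(benzyloxy)phenyl]-3,4-dihydro-2H-pyran-6-carbaldehyde, via vinyllithium 16 (not isolated)
Conditions: n-BuLi, THF, −78 °C; then DMF, −78 → 0 °C; pH 7 buffer
Reagents that add atoms: N,N-dimethylformamide, CN(C)C=O
Why: Tin–lithium exchange on an α-alkoxyvinylstannane is far faster at −78 °C than deprotonation of the benzylic ether positions, and the vinyllithium is formylated by DMF (Bouveault-type formylation) to install C8.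

Step 9
Reactants: 17 aldehyde; 18 ethynylmagnesium bromide
Product: 19 1-{(2R,3R)-3-(benzyloxy)-2-[3,4,5-tris(benzyloxy)phenyl]-3,4-dihydro-2H-pyran-6-yl}prop-2-yn-1-ol (both C8 epimers)
Conditions: THF, −78 → 0 °C; pH 7 buffer
Reagents that add atoms: none
Why: 1,2-Addition of an alkynyl Grignard reagent to the enal brings in C7 and C6; the C8 carbinol centre forms without control, which is immaterial, and the neutral work-up protects the enol ether.

Step 10
Reactants: 19 propargylic alcohol; 20 3,4,5-tris(benzyloxy)benzoic acid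
Product: 21 1-{(2R,3R)-3-(benzyloxy)-2-[3,4,5-tris(benzyloxy)phenyl]-3,4-dihydro-2H-pyran-6-yl}prop-2-yn-1-yl 3,4,5-tris(benzyloxy)benzoate (both C8 epimers)
Conditions: DCC, DMAP (cat.), CH2Cl2, 0 °C → rt
Reagents that add atoms: none
Why: Steglich esterification proceeds under non-acidic conditions that spare the enol ether and the doubly activated carbinol.

Step 11
Reactants: 21 propargylic gallate
Product: 22 (2R,3R)-3-(benzyloxy)-5-hydroxy-2-[3,4,5-tris(benzyloxy)phenyl]chroman-7-yl 3,4,5-tris(benzyloxy)benzoate (hepta-O-benzyl epigallocatechin 7-O-gallate)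
Conditions: [Rh(CO)2Cl]2 (5 mol %), CO (1 atm), ClCH2CH2Cl, 60 °C
Reagents that add atoms: carbon monoxide, [C-]#[O+]
Why: [Rh(CO)2Cl]2 (monovalent rhodium) activates the terminal alkyne, the gallate carbonyl oxygen adds to C7, and a 1,2-acyloxy shift through a dioxolenium moves the ester from C8 to C7, leaving a rhodium carbene at C6 conjugated through C7=C8 with the C8a=C4a enol ether. Ring A then closes in a formal (5+1) mode: the dienyl carbene cyclometalates onto C4a to a rhodacyclohexadiene (or takes up CO to a dienyl ketene that undergoes 6π electrocyclisation), CO insertion and reductive elimination form C5–C6 and C4a–C5, and the cyclohexa-2,4-dienone enolises by loss of the C4a hydrogen to the C5 phenol. The closest known reaction type is the rhodium-catalysed carbonylative benzannulation of 3-acyloxy-1,4-enynes to resorcinol monoesters. No stereocentre is created; C2 and C3 are remote spectators and both C8 epimers of 21 converge on the same arene. The selectivity needed is 1,2- over 1,3-acyloxy migration, which the unsubstituted alkyne terminus secures, while the position of every substituent follows from the enyne connectivity, so C7 is formed as the gallate and C5 as the only free phenol. The endocyclic enol ether holds C4a as a CH terminus within ring C, so only rotation about C8–C8a into the s-cis diene is required and the C4a hydrogen is available for aromatisation.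

Step 12
Reactants: 22 hepta-O-benzyl epigallocatechin 7-O-gallate
Product: 23 epigallocatechin 7-O-gallate
Conditions: H2 (1 atm), Pd(OH)2/C, THF/MeOH, rt
Reagents that add atoms: none
Why: Catalytic hydrogenolysis removes all seven O-benzyl groups under neutral conditions; the aryl gallate and the cyclic benzylic C2–O1 bond are expected to survive, as is usual in catechin gallate chemistry, and the product should be handled with exclusion of air.

Compound list
1 | (S)-4-benzyloxazolidin-2-one | O=C1N[C@@H](Cc2ccccc2)CO1 | starting material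
2 | benzyloxyacetyl chloride | O=C(Cl)COCc1ccccc1 | starting material
3 | N-lithio derivative of 1, lithium (S)-4-benzyl-2-oxooxazolidin-3-ide | [Li]N1[C@@H](Cc2ccccc2)COC1=O | intermediate
4 | (S)-4-benzyl-3-[2-(benzyloxy)acetyl]oxazolidin-2-one | O=C(COCc1ccccc1)N1[C@@H](Cc2ccccc2)COC1=O | intermediate
5 | 3,4,5-tris(benzyloxy)benzaldehyde | O=Cc1cc(OCc2ccccc2)c(OCc2ccccc2)c(OCc2ccccc2)c1 | starting material
6 | (Z)-dibutylboron enolate of 4 | CCCCB(CCCC)O/C(=C\OCc1ccccc1)N1[C@@H](Cc2ccccc2)COC1=O | intermediate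
7 | (S)-4-benzyl-3-[(2S,3R)-2-(benzyloxy)-3-hydroxy-3-[3,4,5-tris(benzyloxy)phenyl]propanoyl]oxazolidin-2-one | O=C([C@@H](OCc1ccccc1)[C@H](O)c1cc(OCc2ccccc2)c(OCc2ccccc2)c(OCc2ccccc2)c1)N1[C@@H](Cc2ccccc2)COC1=O | intermediate
8 | (S)-4-benzyl-3-[(2S,3R)-2-(benzyloxy)-3-[(tert-butyldimethylsilyl)oxy]-3-[3,4,5-tris(benzyloxy)phenyl]propanoyl]oxazolidin-2-one | O=C([C@@H](OCc1ccccc1)[C@H](O[Si](C)(C)C(C)(C)C)c1cc(OCc2ccccc2)c(OCc2ccccc2)c(OCc2ccccc2)c1)N1[C@@H](Cc2ccccc2)COC1=O | intermediate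
9 | (2R,3R)-2-(benzyloxy)-3-[(tert-butyldimethylsilyl)oxy]-3-[3,4,5-tris(benzyloxy)phenyl]propan-1-ol | OC[C@@H](OCc1ccccc1)[C@H](O[Si](C)(C)C(C)(C)C)c1cc(OCc2ccccc2)c(OCc2ccccc2)c(OCc2ccccc2)c1 | intermediate
10 | (trimethylsilyl)acetylene | C#C[Si](C)(C)C | starting material
11 | (2R,3R)-2-(benzyloxy)-3-[(tert-butyldimethylsilyl)oxy]-3-[3,4,5-tris(benzyloxy)phenyl]propyl trifluoromethanesulfonate | O=S(=O)(OC[C@@H](OCc1ccccc1)[C@H](O[Si](C)(C)C(C)(C)C)c1cc(OCc2ccccc2)c(OCc2ccccc2)c(OCc2ccccc2)c1)C(F)(F)F | intermediate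
12 | lithium (trimethylsilyl)acetylide | [Li]C#C[Si](C)(C)C | intermediate
13 | tert-butyl{[(1R,2R)-2-(benzyloxy)-1-[3,4,5-tris(benzyloxy)phenyl]-5-(trimethylsilyl)pent-4-yn-1-yl]oxy}dimethylsilane | C[Si](C)(C)C#CC[C@@H](OCc1ccccc1)[C@H](O[Si](C)(C)C(C)(C)C)c1cc(OCc2ccccc2)c(OCc2ccccc2)c(OCc2ccccc2)c1 | intermediate
14 | (1R,2R)-2-(benzyloxy)-1-[3,4,5-tris(benzyloxy)phenyl]pent-4-yn-1-ol | C#CC[C@@H](OCc1ccccc1)[C@H](O)c1cc(OCc2ccccc2)c(OCc2ccccc2)c(OCc2ccccc2)c1 | intermediate
15 | tributyl{(2R,3R)-3-(benzyloxy)-2-[3,4,5-tris(benzyloxy)phenyl]-3,4-dihydro-2H-pyran-6-yl}stannane | CCCC[Sn](CCCC)(CCCC)C1=CC[C@@H](OCc2ccccc2)[C@@H](c2cc(OCc3ccccc3)c(OCc3ccccc3)c(OCc3ccccc3)c2)O1 | intermediate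
16 | {(2R,3R)-3-(benzyloxy)-2-[3,4,5-tris(benzyloxy)phenyl]-3,4-dihydro-2H-pyran-6-yl}lithium | [Li]C1=CC[C@@H](OCc2ccccc2)[C@@H](c2cc(OCc3ccccc3)c(OCc3ccccc3)c(OCc3ccccc3)c2)O1 | intermediate
17 | (2R,3R)-3-(benzyloxy)-2-[3,4,5-tris(benzyloxy)phenyl]-3,4-dihydro-2H-pyran-6-carbaldehyde | O=CC1=CC[C@@H](OCc2ccccc2)[C@@H](c2cc(OCc3ccccc3)c(OCc3ccccc3)c(OCc3ccccc3)c2)O1 | intermediate
18 | ethynylmagnesium bromide | C#C[Mg]Br | starting material
19 | 1-{(2R,3R)-3-(benzyloxy)-2-[3,4,5-tris(benzyloxy)phenyl]-3,4-dihydro-2H-pyran-6-yl}prop-2-yn-1-ol, both C8 epimers | C#CC(O)C1=CC[C@@H](OCc2ccccc2)[C@@H](c2cc(OCc3ccccc3)c(OCc3ccccc3)c(OCc3ccccc3)c2)O1 | intermediate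
20 | 3,4,5-tris(benzyloxy)benzoic acid | O=C(O)c1cc(OCc2ccccc2)c(OCc2ccccc2)c(OCc2ccccc2)c1 | starting material
21 | 1-{(2R,3R)-3-(benzyloxy)-2-[3,4,5-tris(benzyloxy)phenyl]-3,4-dihydro-2H-pyran-6-yl}prop-2-yn-1-yl 3,4,5-tris(benzyloxy)benzoate, both C8 epimers | C#CC(OC(=O)c1cc(OCc2ccccc2)c(OCc2ccccc2)c(OCc2ccccc2)c1)C1=CC[C@@H](OCc2ccccc2)[C@@H](c2cc(OCc3ccccc3)c(OCc3ccccc3)c(OCc3ccccc3)c2)O1 | intermediate
22 | (2R,3R)-3-(benzyloxy)-5-hydroxy-2-[3,4,5-tris(benzyloxy)phenyl]chroman-7-yl 3,4,5-tris(benzyloxy)benzoate | O=C(Oc1cc(O)c2c(c1)O[C@H](c1cc(OCc3ccccc3)c(OCc3ccccc3)c(OCc3ccccc3)c1)[C@H](OCc1ccccc1)C2)c1cc(OCc2ccccc2)c(OCc2ccccc2)c(OCc2ccccc2)c1 | intermediate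
23 | epigallocatechin 7-O-gallate, (2R,3R)-3,5-dihydroxy-2-(3,4,5-trihydroxyphenyl)chroman-7-yl 3,4,5-trihydroxybenzoate | O=C(Oc1cc(O)c2c(c1)O[C@H](c1cc(O)c(O)c(O)c1)[C@H](O)C2)c1cc(O)c(O)c(O)c1 | target

Total step count: 12
Longest linear sequence: 12 steps (from 1 and 2 to 23)

Steps most likely to fail

1. Step 11. The bulky, electron-rich aroyloxy group may migrate slowly, so that a 1,3-acyloxy shift to an allenyl ester, ionisation of the C8–O bond or rhodium-induced decomposition of the enol ether could outrun carbene formation and CO uptake. The fallback sets out from 19 and removes the gallate from the role of migrating group. Acetylation (Ac2O, Et3N, DMAP, CH2Cl2) should give the propargylic acetate F1. The same CO benzannulation ([Rh(CO)2Cl]2, CO, ClCH2CH2Cl, 60 °C), now with a small acyl group, should give the 5-hydroxy 7-acetate F2. Mitsunobu benzylation of the lone C5 phenol (BnOH, PPh3, DIAD, THF) should give the 5-O-benzyl 7-acetate F3. Methanolysis (K2CO3, MeOH/THF) should free the C7 phenol F4, and Steglich esterification with 20 (DCC, DMAP) should give the octa-O-benzyl 7-gallate F5. Hydrogenolysis under the conditions of step 12 then returns to the route at 23.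

2. Step 7. Protonation of the alkenyl tungstate by triethylammonium may outrun stannyl transfer, or the vinylstannane may lose tin on isolation, leaving the tin-free enol ether. The fallback sets out from 14 and makes C8a electrophilic instead. Catalytic cycloisomerisation (W(CO)6 cat., Et3N, THF, hν, 60 °C) should give the 6-unsubstituted dihydropyran F6. Oxidation of the enol ether with pyridinium chlorochromate (C5H5NH[CrO3Cl], CH2Cl2) should give the δ-lactone F7. Enolisation and O-phosphorylation (KN(SiMe3)2, (PhO)2P(O)Cl, THF/HMPA, −78 °C) should give the ketene acetal phosphate F8. Methoxycarbonylation (Pd(PPh3)4, CO, MeOH, Et3N, DMF, 60 °C) should give the methyl ester F9, which i-Bu2AlH (CH2Cl2, −78 °C) should reduce to the allylic alcohol F10. Oxidation with MnO2 (CH2Cl2) returns to the route at 17.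

3. Step 5. Base-induced elimination of the β-alkoxy triflate or its decomposition before substitution may compete with alkynylation at the β-branched primary carbon. The fallback sets out from 9 and builds the alkyne by carbonyl homologation. Dess–Martin oxidation should give the α-benzyloxy aldehyde F11, which is used cold and at once to limit epimerisation. Wittig reaction with Ph3P=CHOMe (from the phosphonium chloride and KN(SiMe3)2, THF, −78 °C) should give the methyl enol ether F12. Hydrolysis with Hg(OAc)2 in aqueous THF followed by KI should give the one-carbon homologated aldehyde F13. The Ohira–Bestmann reagent (dimethyl (1-diazo-2-oxopropyl)phosphonate, K2CO3, MeOH, 0 °C) should convert it into the terminal alkyne F14. Desilylation with Bu4NF returns to the route at 14.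

Further compounds
F1 | step 11 | 1-{(2R,3R)-3-(benzyloxy)-2-[3,4,5-tris(benzyloxy)phenyl]-3,4-dihydro-2H-pyran-6-yl}prop-2-yn-1-yl acetate | C#CC(OC(C)=O)C1=CC[C@@H](OCc2ccccc2)[C@@H](c2cc(OCc3ccccc3)c(OCc3ccccc3)c(OCc3ccccc3)c2)O1
F2 | step 11 | (2R,3R)-3-(benzyloxy)-5-hydroxy-2-[3,4,5-tris(benzyloxy)phenyl]chroman-7-yl acetate | CC(=O)Oc1cc(O)c2c(c1)O[C@H](c1cc(OCc3ccccc3)c(OCc3ccccc3)c(OCc3ccccc3)c1)[C@H](OCc1ccccc1)C2
F3 | step 11 | (2R,3R)-3,5-bis(benzyloxy)-2-[3,4,5-tris(benzyloxy)phenyl]chroman-7-yl acetate | CC(=O)Oc1cc(OCc3ccccc3)c2c(c1)O[C@H](c1cc(OCc3ccccc3)c(OCc3ccccc3)c(OCc3ccccc3)c1)[C@H](OCc1ccccc1)C2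
F4 | step 11 | (2R,3R)-3,5-bis(benzyloxy)-2-[3,4,5-tris(benzyloxy)phenyl]chroman-7-ol | Oc1cc(OCc3ccccc3)c2c(c1)O[C@H](c1cc(OCc3ccccc3)c(OCc3ccccc3)c(OCc3ccccc3)c1)[C@H](OCc1ccccc1)C2
F5 | step 11 | (2R,3R)-3,5-bis(benzyloxy)-2-[3,4,5-tris(benzyloxy)phenyl]chroman-7-yl 3,4,5-tris(benzyloxy)benzoate | O=C(Oc1cc(OCc3ccccc3)c2c(c1)O[C@H](c1cc(OCc3ccccc3)c(OCc3ccccc3)c(OCc3ccccc3)c1)[C@H](OCc1ccccc1)C2)c1cc(OCc2ccccc2)c(OCc2ccccc2)c(OCc2ccccc2)c1
F6 | step 7 | (2R,3R)-3-(benzyloxy)-2-[3,4,5-tris(benzyloxy)phenyl]-3,4-dihydro-2H-pyran | C1=CC[C@@H](OCc2ccccc2)[C@@H](c2cc(OCc3ccccc3)c(OCc3ccccc3)c(OCc3ccccc3)c2)O1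
F7 | step 7 | (5R,6R)-5-(benzyloxy)-6-[3,4,5-tris(benzyloxy)phenyl]tetrahydro-2H-pyran-2-one | O=C1CC[C@@H](OCc2ccccc2)[C@@H](c2cc(OCc3ccccc3)c(OCc3ccccc3)c(OCc3ccccc3)c2)O1
F8 | step 7 | (2R,3R)-3-(benzyloxy)-2-[3,4,5-tris(benzyloxy)phenyl]-3,4-dihydro-2H-pyran-6-yl diphenyl phosphate | O=P(OC1=CC[C@@H](OCc2ccccc2)[C@@H](c2cc(OCc3ccccc3)c(OCc3ccccc3)c(OCc3ccccc3)c2)O1)(Oc1ccccc1)Oc1ccccc1
F9 | step 7 | methyl (2R,3R)-3-(benzyloxy)-2-[3,4,5-tris(benzyloxy)phenyl]-3,4-dihydro-2H-pyran-6-carboxylate | COC(=O)C1=CC[C@@H](OCc2ccccc2)[C@@H](c2cc(OCc3ccccc3)c(OCc3ccccc3)c(OCc3ccccc3)c2)O1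
F10 | step 7 | {(2R,3R)-3-(benzyloxy)-2-[3,4,5-tris(benzyloxy)phenyl]-3,4-dihydro-2H-pyran-6-yl}methanol | OCC1=CC[C@@H](OCc2ccccc2)[C@@H](c2cc(OCc3ccccc3)c(OCc3ccccc3)c(OCc3ccccc3)c2)O1
F11 | step 5 | (2S,3R)-2-(benzyloxy)-3-[(tert-butyldimethylsilyl)oxy]-3-[3,4,5-tris(benzyloxy)phenyl]propanal | O=C[C@@H](OCc1ccccc1)[C@H](O[Si](C)(C)C(C)(C)C)c1cc(OCc2ccccc2)c(OCc2ccccc2)c(OCc2ccccc2)c1
F12 | step 5 | tert-butyl{[(1R,2R)-2-(benzyloxy)-4-methoxy-1-[3,4,5-tris(benzyloxy)phenyl]but-3-en-1-yl]oxy}dimethylsilane, E/Z mixture | COC=C[C@@H](OCc1ccccc1)[C@H](O[Si](C)(C)C(C)(C)C)c1cc(OCc2ccccc2)c(OCc2ccccc2)c(OCc2ccccc2)c1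
F13 | step 5 | (3R,4R)-3-(benzyloxy)-4-[(tert-butyldimethylsilyl)oxy]-4-[3,4,5-tris(benzyloxy)phenyl]butanal | O=CC[C@@H](OCc1ccccc1)[C@H](O[Si](C)(C)C(C)(C)C)c1cc(OCc2ccccc2)c(OCc2ccccc2)c(OCc2ccccc2)c1
F14 | step 5 | tert-butyl{[(1R,2R)-2-(benzyloxy)-1-[3,4,5-tris(benzyloxy)phenyl]pent-4-yn-1-yl]oxy}dimethylsilane | C#CC[C@@H](OCc1ccccc1)[C@H](O[Si](C)(C)C(C)(C)C)c1cc(OCc2ccccc2)c(OCc2ccccc2)c(OCc2ccccc2)c1
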